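## Structural features

Local labels used throughout: C1 is the ketone carbon; C2 is the seven-ring CH carrying a 4-hydroxyphenyl group (ring D); C3 is the CH shared by the seven- and five-membered rings; C4 is the indane CH carrying the second 4-hydroxyphenyl group (ring E); C5 is the indane CH carrying the 3,5-dihydroxyphenyl group (ring C). Ring A is the resorcinol ring bonded to C1 and C2 through adjacent carbons. Ring B is the pentasubstituted resorcinol ring bonded to C1, C3 and C5 through three adjacent carbons.

C1, ring A, C2, C3 and ring B form a dibenzo-fused cycloheptanone. Ring B, C3, C4 and C5 form an indane fused to it along the ring B–C3 bond. The four contiguous stereocentres are C2 (S), C3 (R), C4 (S), C5 (S), with H2/H3, H3/H4 and H4/H5 all trans. C2–H and C3–H are each benzylic and ortho to the diaryl ketone, so both can be equilibrated through dienolates; C4 and C5 cannot. The eight free phenols are oxidation-sensitive, and the electron-rich benzhydryl positions ionize in strong acid.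

The real difficulty is the unsymmetrical seven-membered diaryl ketone joined to an all-trans indane around one crowded ring B, with absolute control at C4/C5. A further hazard is that ring C sits cis-1,3 to C2 and would compete for any secondary cation placed at C2.

The key step exploits two features. Ring A carries C1 and C2 on adjacent carbons, so C1–ring A–C2 is a ring-opened 1,3-diarylisobenzofuran. Ring B carries C5 and the C3=C4 styrene on adjacent carbons, so it is a pentadienyl cation in waiting.

## Logic of the disconnections

19 ⇒ 18. The eight O–methyl bonds are cut. Methyl ethers are the only groups that survive the organolithium and cation chemistry. The forward step must be a global demethylation that leaves the C2–C5 centres untouched.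

18 ⇒ 16. The C2–H and C3–H bonds are cut to give a C2=C3 alkene. Both centres are gamma to the C1 ketone and can be set by equilibration, so they need not be carried through the ring construction. Two stereocentres disappear. The forward step must reduce a tetrasubstituted alkene without touching the ketone and then equilibrate C2 and C3.

16 ⇒ 12 (key disconnection). The C2–C3 bond (seven-membered ring) and the C4–C5 bond (indane) are cut, and the C1 ketone is folded with C2 into a lactol. In one sentence: a carbinol and a lactol on ring B are ionized to a pentadienyl cation and an isobenzofuran, which together close the indane and the seven-membered ketone. The tetracycle becomes a single ring B with three acyclic arms and no stereocentre that matters. The forward step must order three cationic events and control the sense of one electrocyclization.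

12 ⇒ 6 + 10. The ring B–C1 bond is cut. This is the classical aryl-metal/phthalide route to isobenzofuran precursors and is fully convergent. The forward step needs mono-addition to the lactone without deprotonation of its benzylic C–H.

10 ⇒ 7 + 8. The C2–ring A bond and the lactone C–O bond are cut. Ring A arrives with the C1 carboxyl already in place. The forward step needs an ortho-metalated benzoate.

6 ⇒ 4 + 1. The C5–ring B bond is cut, giving an aryllithium and an aldehyde. The forward step needs mono-exchange of a symmetric dibromide.

4 ⇒ 2 + 3. The C3=C4 double bond is cut (olefination). The forward step must be E-selective.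

2 ⇒ 1. The two C–Br bonds on ring B are cut. The forward step needs bromination at both positions ortho to the formyl group.

## Other disconnections considered

Alternative 1: Cut the C1–ring B bond. The forward key step is an intramolecular Friedel–Crafts acylation of the seco-acid A1 onto ring B; this is the route that comes to mind first. A1 already holds all four stereocentres. C2 is then a benzhydryl centre with no carbonyl to equilibrate it until after the ring has closed, so C2–C3 must be built by a separate stereoselective step on a preformed indane. The indane, the C2–C3 bond and the seven-membered ring each cost their own operations, whereas the chosen plan makes both rings in one.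

Alternative 2: Cut C3–C4 and the C2–ring A bond. The forward key step ionizes the C4 carbinol of the stilbene ketone A2; the alkene closes the indane and ring A is to capture the resulting C2 cation. The C5 centre of A2 could be set by dynamic kinetic resolution of the ketone precursor. However, once the indane has closed, the secondary C2 cation lies cis-1,3 to ring C. Ring C is more electron-rich than the acyl-deactivated ring A and reaches C2 through a six-membered transition state (a bridged bicyclo[3.2.1] closure), against a seven-membered one for ring A. The chosen plan never exposes a secondary C2 cation to ring C.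

Alternative 3: Cut both bonds from ring B to the seven-membered ring (C1–ring B and C3–ring B). The forward key step inserts ring B as an aryne (from A5) into the C1–C2 bond of the indanone beta-keto ester A3, expanding it to the dibenzosuberone A4. The regiochemistry is right, because the acyl group ends up next to the aryne methoxy group. But A4 lacks the indane: the ester on C3 must be removed, and C3–C4, C4–C5 and C5–ring B must still be formed with two non-epimerizable centres, which needs many more steps than the chosen plan.

Key step: step 6

Remarks on the chemistry (assumptions, one line each):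
- 2-Bromo-3,5-dimethoxybenzoic acid (7) is taken as purchasable; otherwise it follows from one bromination of 3,5-dimethoxybenzoic acid.
- The (S)-configured acid of step 6 is taken to give the (4S,5S) series; if the sense proves opposite, its (R)-antipode is used.
- For fixed (4S,5S), the natural (2S,3R) arrangement is taken to be the thermodynamic one (C3 substituent trans to the C4 aryl group, C2 aryl group anti to C4).

## Route

Step 1
Reactants: 1 3,5-dimethoxybenzaldehyde
Product: 2 2,6-dibromo-3,5-dimethoxybenzaldehyde
Conditions: Br2 (2.2 equiv), AcOH, 23 °C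
Reagents that add atoms: bromine, BrBr
Why: Electrophilic aromatic bromination; each bromine should enter ortho to the formyl group and para to a methoxy group, the carbon between the two methoxy groups being the most hindered.

Step 2
Reactants: 2 2,6-dibromo-3,5-dimethoxybenzaldehyde; 3 diethyl (4-methoxybenzyl)phosphonate
Product: 4 1,3-dibromo-4,6-dimethoxy-2-[(E)-2-(4-methoxyphenyl)ethenyl]benzene
Conditions: NaH, THF, 0 to 23 °C
Reagents that add atoms: none
Why: Horner–Wadsworth–Emmons olefination; the aryl-stabilized phosphonate anion should give the E-stilbene.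

Step 3
Reactants: 4 1,3-dibromo-4,6-dimethoxy-2-[(E)-2-(4-methoxyphenyl)ethenyl]benzene; 1 3,5-dimethoxybenzaldehyde
Product: 6 rac-{3-bromo-4,6-dimethoxy-2-[(E)-2-(4-methoxyphenyl)ethenyl]phenyl}(3,5-dimethoxyphenyl)methanol, via aryllithium 5 (not isolated)
Conditions: n-BuLi (1.05 equiv), THF, −78 °C; then 1, −78 to −20 °C; aq. NaHCO3
Reagents that add atoms: none
Why: Bromine–lithium exchange on the symmetric dibromide gives one monolithio species, which adds to the aldehyde; the carbinol centre is racemic and is erased in step 6.

Step 4
Reactants: 7 2-bromo-3,5-dimethoxybenzoic acid; 8 4-methoxybenzaldehyde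
Product: 10 rac-4,6-dimethoxy-3-(4-methoxyphenyl)-2-benzofuran-1(3H)-one, via dilithio benzoate 9 (not isolated)
Conditions: n-BuLi (2.1 equiv), THF, −78 °C; then 8; then 2 M HCl, 23 °C
Reagents that add atoms: none
Why: Parham-type sequence: carboxylate formation, bromine–lithium exchange ortho to it, addition to the aldehyde and acid-induced lactonization; the C3 centre of the phthalide is racemic and is erased in step 6.

Step 5
Reactants: 6 rac-{3-bromo-4,6-dimethoxy-2-[(E)-2-(4-methoxyphenyl)ethenyl]phenyl}(3,5-dimethoxyphenyl)methanol; 10 rac-4,6-dimethoxy-3-(4-methoxyphenyl)-2-benzofuran-1(3H)-one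
Product: 12 1-{3-[(3,5-dimethoxyphenyl)(hydroxy)methyl]-4,6-dimethoxy-2-[(E)-2-(4-methoxyphenyl)ethenyl]phenyl}-4,6-dimethoxy-3-(4-methoxyphenyl)-1,3-dihydro-2-benzofuran-1-ol (mixture of diastereomers), via dilithio alkoxide 11 (not isolated)
Conditions: n-BuLi (2.1 equiv), THF, −78 °C; MgBr2·OEt2, −78 to −40 °C; then 10, −40 to 0 °C; pH 7 buffer
Reagents that add atoms: none
Why: Alkoxide formation and bromine–lithium exchange, transmetalation to the less basic arylmagnesium and mono-addition to the lactone carbonyl (the classical aryl-metal/phthalide route to lactols of 1,3-diarylisobenzofurans); all stereocentres of 12 are erased in step 6.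

Step 6
Reactants: 12 1-{3-[(3,5-dimethoxyphenyl)(hydroxy)methyl]-4,6-dimethoxy-2-[(E)-2-(4-methoxyphenyl)ethenyl]phenyl}-4,6-dimethoxy-3-(4-methoxyphenyl)-1,3-dihydro-2-benzofuran-1-ol
Product: 16 (4S,5S)-2,3-didehydro octa-O-methyl ether of the target (C2=C3 alkene, C1 ketone), via isobenzofuran cation 13 (not isolated), via indanyl cation 14 (not isolated), via bridged oxocarbenium ion 15 (not isolated)
Conditions: (S)-3,3'-bis(2,4,6-triisopropylphenyl)-1,1'-binaphthyl-2,2'-diyl N-triflylphosphoramide (10 mol %), 5 Å MS, toluene (0.01 M), −40 to 0 °C, Ar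
Reagents that add atoms: none
Why: Proposed new method: the chiral acid should dehydrate the lactol of 12 to a 1,3-diarylisobenzofuran and ionize the bis-benzylic carbinol, giving 13 as a contact ion pair with the chiral anion. The pentadienyl cation of 13 (C5, two ring B carbons, C3, C4) closes the indane by a conrotatory 4π-electrocyclization (formally 5-endo-trig); the closest known reaction type is the acid-mediated cyclization of (2-styrylaryl)(aryl)methanols to 2,3-trans-diarylindanyl cations, here run under a chiral counteranion as in catalytic asymmetric Nazarov cyclizations. Conrotation of the E-alkene places the C4 and C5 aryl groups trans, and the confined anion is to select one of the two mirror-image conrotatory senses, which fixes (4S,5S). The indanyl cation 14 is then alkylated by the nucleophilic furan carbon C2, which closes the seven-membered carbocycle (six-membered transition state counted through the furan oxygen), restores benzenoid ring A and gives 15. Heterolysis of the C2–O bond of 15 returns the C1 ketone and a tertiary diarylmethyl cation at C2, which loses the C3 proton to give the C2=C3 alkene; this alkylation and ring opening follows the known acid-induced ring-opening recyclizations of furans. The step needs ring A, not the more electron-rich ring C, to form the second ring: ring C can reach the C3 cation only through a strained bicyclo[2.2.1] closure, and it never meets a secondary C2 cation because C2 arrives as a nucleophile and becomes cationic only as a hindered tertiary centre with an E1 exit. The ketone oxygen stays masked in the furan until the C–C bond is made, and the sieves remove the two equivalents of water.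

Step 7
Reactants: 16 (4S,5S)-2,3-didehydro octa-O-methyl ether of the target
Product: 18 (2S,3R,4S,5S)-octa-O-methyl ether of the target, via epimer mixture 17 (not isolated)
Conditions: Mn(dpm)3 [tris(2,2,6,6-tetramethyl-3,5-heptanedionato)manganese] (10 mol %), PhSiH3, t-BuOOH, i-PrOH/CH2Cl2, 23 °C; then KOt-Bu (0.3 equiv), t-BuOH/THF, 40 °C, Ar
Reagents that add atoms: none
Why: Metal-hydride hydrogen atom transfer hydrogenation: H-atom transfer to C3 gives the diaryl-stabilized C2 radical, which takes the second hydrogen, a radical path that tolerates the tetrasubstituted alkene and the ketone. KOt-Bu then equilibrates C2 and C3 through the two ortho-quinodimethane dienolates of the C1 ketone, which should place the C3 substituent trans to the C4 aryl group and the C2 aryl group anti to C4, i.e. (2S,3R). C4 and C5 are not acidic and keep their configuration.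

Step 8
Reactants: 18 (2S,3R,4S,5S)-octa-O-methyl ether of the target
Product: 19 CNP0116600.1, the (2S,3R,4S,5S)-octaphenol (target)
Conditions: BBr3 (20 equiv), CH2Cl2, −78 to 23 °C; then MeOH, H2O
Reagents that add atoms: none
Why: Lewis acid cleavage of the eight aryl methyl ethers; no leaving group is present at C2–C5, so no carbon-centred cation can form there and the four stereocentres should be retained.

## Compound list

1 | 3,5-dimethoxybenzaldehyde | COc1cc(C=O)cc(OC)c1 | starting material
2 | 2,6-dibromo-3,5-dimethoxybenzaldehyde | COc1cc(OC)c(Br)c(C=O)c1Br | intermediate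
3 | diethyl (4-methoxybenzyl)phosphonate | CCOP(=O)(Cc1ccc(OC)cc1)OCC | starting material
4 | 1,3-dibromo-4,6-dimethoxy-2-[(E)-2-(4-methoxyphenyl)ethenyl]benzene | COc1cc(OC)c(Br)c(/C=C/c2ccc(OC)cc2)c1Br | intermediate
5 | {3-bromo-4,6-dimethoxy-2-[(E)-2-(4-methoxyphenyl)ethenyl]phenyl}lithium | COc1cc(OC)c(Br)c(/C=C/c2ccc(OC)cc2)c1[Li] | intermediate
6 | rac-{3-bromo-4,6-dimethoxy-2-[(E)-2-(4-methoxyphenyl)ethenyl]phenyl}(3,5-dimethoxyphenyl)methanol | COc1cc(OC)c(Br)c(/C=C/c2ccc(OC)cc2)c1C(O)c1cc(OC)cc(OC)c1 | intermediate
7 | 2-bromo-3,5-dimethoxybenzoic acid | COc1cc(OC)c(Br)c(C(=O)O)c1 | starting material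
8 | 4-methoxybenzaldehyde | COc1ccc(C=O)cc1 | starting material
9 | lithium 2-lithio-3,5-dimethoxybenzoate | COc1cc(OC)c([Li])c(C(=O)O[Li])c1 | intermediate
10 | rac-4,6-dimethoxy-3-(4-methoxyphenyl)-2-benzofuran-1(3H)-one | COc1ccc(cc1)C1OC(=O)c2cc(OC)cc(OC)c12 | intermediate
11 | lithium alkoxide of 6 lithiated at the former C–Br carbon | COc1cc(OC)c([Li])c(/C=C/c2ccc(OC)cc2)c1C(O[Li])c1cc(OC)cc(OC)c1 | intermediate
12 | 1-{3-[(3,5-dimethoxyphenyl)(hydroxy)methyl]-4,6-dimethoxy-2-[(E)-2-(4-methoxyphenyl)ethenyl]phenyl}-4,6-dimethoxy-3-(4-methoxyphenyl)-1,3-dihydro-2-benzofuran-1-ol, mixture of diastereomers | COc1ccc(cc1)C2OC(O)(c3c(OC)cc(OC)c(C(O)c4cc(OC)cc(OC)c4)c3/C=C/c3ccc(OC)cc3)c3cc(OC)cc(OC)c23 | intermediate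
13 | isobenzofuran-tethered diarylmethyl (pentadienyl) cation | COc1cc(OC)c2c(-c3ccc(OC)cc3)oc(-c3c(OC)cc(OC)c([CH+]c4cc(OC)cc(OC)c4)c3/C=C/c3ccc(OC)cc3)c2c1 | intermediate
14 | (4S,5S)-indanyl cation (cation at C3) carrying the isobenzofuran | COc1cc(OC)c2c(-c3ccc(OC)cc3)oc(-c3c(OC)cc(OC)c4c3[CH+][C@H](c3ccc(OC)cc3)[C@H]4c3cc(OC)cc(OC)c3)c2c1 | intermediate
15 | (4R,5S)-oxygen-bridged oxocarbenium ion (C1=O+–C2), transient centres C2 and C3 undefined | COc1cc(OC)c2c(c1)C1=[O+]C2(c2ccc(OC)cc2)C2c3c1c(OC)cc(OC)c3[C@H](c1cc(OC)cc(OC)c1)[C@H]2c1ccc(OC)cc1 | intermediate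
16 | (4S,5S)-2,3-didehydro octa-O-methyl ether of the target | O=C1c2cc(OC)cc(OC)c2C(c2ccc(OC)cc2)=C2c3c1c(OC)cc(OC)c3[C@H](c1cc(OC)cc(OC)c1)[C@H]2c1ccc(OC)cc1 | intermediate
17 | (4S,5S)-octa-O-methyl ether as a mixture of C2/C3 epimers | O=C1c2cc(OC)cc(OC)c2C(c2ccc(OC)cc2)C2c3c1c(OC)cc(OC)c3[C@H](c1cc(OC)cc(OC)c1)[C@H]2c1ccc(OC)cc1 | intermediate
18 | (2S,3R,4S,5S)-octa-O-methyl ether of the target | O=C1c2cc(OC)cc(OC)c2[C@H](c2ccc(OC)cc2)[C@@H]2c3c1c(OC)cc(OC)c3[C@H](c1cc(OC)cc(OC)c1)[C@H]2c1ccc(OC)cc1 | intermediate
19 | CNP0116600.1, (2S,3R,4S,5S)-octaphenol | O=C1c2cc(O)cc(O)c2[C@H](c2ccc(O)cc2)[C@@H]2c3c1c(O)cc(O)c3[C@H](c1cc(O)cc(O)c1)[C@H]2c1ccc(O)cc1 | target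

## Step count and least certain steps

Total step count: 8. Longest linear sequence: 7 (steps 1, 2, 3, 5, 6, 7, 8).

Step 6 (key step, proposed new method). The most likely failure is weak enantiofacial control of the conrotatory closure, because the all-methylated cation offers the chiral anion no hydrogen-bonding handle. A second hazard is elimination of the C3 cation towards C4 (indene formation) before the furan carbon captures it.
Fallback (resolution instead of asymmetric induction): it sets out from 12 and comes back at 19. The same ring construction is run with an achiral acid (CF3CO2H, CH2Cl2, −30 °C), and 16 and then 18 are carried as racemates through step 7. BCl3 (CH2Cl2, −78 to 0 °C) removes only the methyl group ortho to the chelating C1 ketone, giving the ring B monophenol F1 as a racemate. Acylation with (1S)-camphanic chloride (Et3N, DMAP) gives the diastereomeric esters, the (2S,3R,4S,5S)-camphanate F2 and its (2R,3S,4R,5R)-diastereomer F3, which are separated by chromatography or crystallization. Methanolysis of F2 (K2CO3, MeOH) returns F1 as a single enantiomer, and BBr3 under the conditions of step 8 gives 19.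

Step 7. Hydrogen atom transfer to the shielded tetrasubstituted alkene may stall, or the persistent diaryl C2 radical may not pick up the second hydrogen. The base equilibration may also stop at a mixture of epimers.
Fallback (electron-transfer reduction and re-oxidation): it sets out from 16 and comes back at 17. Li in NH3/THF with t-BuOH at −78 °C should reduce both the conjugated alkene and the ketone to the saturated benzhydrol F4; Dess–Martin periodinane restores the ketone to give 17, which enters the KOt-Bu equilibration of step 7.

Step 5. The hindered aryl metal may deprotonate the acidic benzylic C–H of lactone 10 instead of adding to its carbonyl, or the adduct may take up a second aryl group.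
Fallback (open-chain acyl donor): it sets out from 10 (with 6) and comes back at 12. Aminolysis of 10 (Me3Al, MeNHOMe·HCl) gives the hydroxy Weinreb amide F5, which is silylated (Et3SiOTf, 2,6-lutidine) to the triethylsilyl ether F6. Addition of 11 gives the silyl-protected ketone F7, and Bu4NF/AcOH releases the hydroxy ketone, which closes to lactol 12.

Step 1. The second bromination may go to the carbon between the two methoxy groups, or over-bromination may occur.
Fallback (directed metalation instead of electrophilic substitution): it sets out from purchased 1,5-dibromo-2,4-dimethoxybenzene in place of 1 and comes back at 2. LDA (THF, −78 °C) deprotonates between the two bromines to give the aryllithium F8, which is formylated with DMF to give 2.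

## Further compounds

F1 | step 6 | (2S,3R,4S,5S)-hepta-O-methyl ether of the target with the free phenol on ring B ortho to the ketone | O=C1c2cc(OC)cc(OC)c2[C@H](c2ccc(OC)cc2)[C@@H]2c3c1c(O)cc(OC)c3[C@H](c1cc(OC)cc(OC)c1)[C@H]2c1ccc(OC)cc1
F2 | step 6 | (1S,4R)-camphanate ester of F1 | O=C1c2cc(OC)cc(OC)c2[C@H](c2ccc(OC)cc2)[C@@H]2c3c1c(OC(=O)[C@@]14CC[C@@](C)(C(=O)O1)C4(C)C)cc(OC)c3[C@H](c1cc(OC)cc(OC)c1)[C@H]2c1ccc(OC)cc1
F3 | step 6 | (1S,4R)-camphanate ester of the (2R,3S,4R,5R)-enantiomer of F1 | O=C1c2cc(OC)cc(OC)c2[C@@H](c2ccc(OC)cc2)[C@H]2c3c1c(OC(=O)[C@@]14CC[C@@](C)(C(=O)O1)C4(C)C)cc(OC)c3[C@@H](c1cc(OC)cc(OC)c1)[C@@H]2c1ccc(OC)cc1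
F4 | step 7 | (4S,5S)-octa-O-methyl C1 carbinol with saturated C2–C3, mixture of epimers at C1, C2 and C3 | OC1c2cc(OC)cc(OC)c2C(c2ccc(OC)cc2)C2c3c1c(OC)cc(OC)c3[C@H](c1cc(OC)cc(OC)c1)[C@H]2c1ccc(OC)cc1
F5 | step 5 | rac-2-[hydroxy(4-methoxyphenyl)methyl]-N,3,5-trimethoxy-N-methylbenzamide | CON(C)C(=O)c1cc(OC)cc(OC)c1C(O)c1ccc(OC)cc1
F6 | step 5 | rac-N,3,5-trimethoxy-2-[(4-methoxyphenyl)(triethylsilyloxy)methyl]-N-methylbenzamide | CON(C)C(=O)c1cc(OC)cc(OC)c1C(O[Si](CC)(CC)CC)c1ccc(OC)cc1
F7 | step 5 | {3-[(3,5-dimethoxyphenyl)(hydroxy)methyl]-4,6-dimethoxy-2-[(E)-2-(4-methoxyphenyl)ethenyl]phenyl}{3,5-dimethoxy-2-[(4-methoxyphenyl)(triethylsilyloxy)methyl]phenyl}methanone, mixture of diastereomers | COc1ccc(cc1)C(O[Si](CC)(CC)CC)c1c(OC)cc(OC)cc1C(=O)c1c(OC)cc(OC)c(C(O)c2cc(OC)cc(OC)c2)c1/C=C/c1ccc(OC)cc1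
F8 | step 1 | (2,6-dibromo-3,5-dimethoxyphenyl)lithium | COc1cc(OC)c(Br)c([Li])c1Br
A1 | alternative 1 | seco-acid: octa-O-methyl indane with C3 bearing CH(4-methoxyphenyl)(2-carboxy-4,6-dimethoxyphenyl), stereocentres as in 18 | OC(=O)c1cc(OC)cc(OC)c1[C@H](c1ccc(OC)cc1)[C@@H]1c2cc(OC)cc(OC)c2[C@H](c2cc(OC)cc(OC)c2)[C@H]1c1ccc(OC)cc1
A2 | alternative 2 | {3-[(1S,2S)-1-(3,5-dimethoxyphenyl)-2-hydroxy-2-(4-methoxyphenyl)ethyl]-4,6-dimethoxy-2-[(E)-2-(4-methoxyphenyl)ethenyl]phenyl}(3,5-dimethoxyphenyl)methanone | COc1cc(OC)c(C(=O)c2cc(OC)cc(OC)c2)c(/C=C/c2ccc(OC)cc2)c1[C@H](c1cc(OC)cc(OC)c1)[C@H](O)c1ccc(OC)cc1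
A3 | alternative 3 | methyl (3S)-4,6-dimethoxy-3-(4-methoxyphenyl)-1-oxo-2,3-dihydro-1H-indene-2-carboxylate (C2 epimerizable) | COC(=O)C1C(=O)c2cc(OC)cc(OC)c2[C@@H]1c1ccc(OC)cc1
A4 | alternative 3 | ring-expanded tetramethoxy dibenzosuberone with the 4-methoxyphenyl group on C2 and a methyl ester on C3 (C3 epimerizable) | O=C1c2cc(OC)cc(OC)c2[C@H](c2ccc(OC)cc2)C(C(=O)OC)c2cc(OC)cc(OC)c12
A5 | alternative 3 | 3,5-dimethoxy-2-(trimethylsilyl)phenyl trifluoromethanesulfonate | COc1cc(OC)c([Si](C)(C)C)c(OS(=O)(=O)C(F)(F)F)c1
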